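**Conventions.** Locants follow the seco-guaiane skeleton: ring carbons C1 (carbinol bearing the butenoyl chain C2(=O)–C3=C4–C15), C5 (isovalerate), C6 (lactone oxygen), C7 (bears C11(=C13H2)–C12(=O)), C8 (CH2), C9 (CHOH), C10 (CH–C14H3). α is the ring face of the C7–C11 bond (in the target also C6–O, C10–CH3 and C1–OH); β is the other face (C5–O, C9–O, C1–C2).

**Remark on the chemistry.** (S)-But-3-yn-2-ol (13) is used as one enantiomer only so that 14–19 are single diastereomers; its stereocentre becomes C4 and turns sp2 in step 14, so either enantiomer would serve.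

## The problem

The target is a 4,5-seco-guaiane lactone: a cycloheptane cis-fused at C6–C7 to an α-methylene-γ-butyrolactone, with six stereocentres on seven ring carbons (C1, C5, C6, C7, C9, C10; only C8 is CH2). The hardest is C1, a fully substituted carbinol that carries the (E)-but-2-enoyl group, lies between two stereocentres, and must be trans to the C5 oxygen and cis to the C10 methyl. Addition of a carbon nucleophile to a C1 ketone flanked by an α-oxygen would be expected to give the opposite (cis-diol) arrangement. Four oxygens must end in four different states: lactone (C6), isovalerate (C5), free secondary alcohol (C9) and free tertiary alcohol (C1). C7 is the natural anchor: a C12 carboxyl tethered to C7 can fix C6, the C6 oxygen and the C10 methyl can then steer reagents at the C1/C5 pair, and C9 can be set from C7 across the ring, leaving C10 to be set relative to C9. The α-methylene lactone and the α′-hydroxy enone are base-labile Michael acceptors, a free C5–OH β to the C2 ketone would allow retro-aldol ring cleavage, and the 9-OH/2-C=O pair can form a hemiketal; both acceptors and the ester should therefore appear late, under neutral or mildly acidic conditions. The feature the plan exploits is that C1 and C6 are 1,3-related carbinol carbons joined through C5, that is, the two ends of an allyl unit C1–C5–C6, while the C12 carboxyl on C7 can reach only C6, on the α face, to close the five-membered lactone ring. Ionizing a C1 carbinol therefore moves the oxygen to C6 and leaves a C1=C5 alkene, from which the trans C1/C5 diol follows by anti opening of an epoxide.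

## Retrosynthesis

**21 ⇒ 20 ⇒ 19 ⇒ 18 (no skeletal bond cut).** The (E)-enone and the two free hydroxyls are removed first. 21 comes from bis-silyl ether 20 by fluoride, 20 from propargylic ester 19 by a gold-catalysed 1,3-acyloxy shift and hydrolysis, and 19 from diester 18 by silylation of the tertiary alcohol. The enone is traced to a C2≡C3 alkyne with an ester on C4 and not to a C2–C3 cut, for three reasons: the alkyne survives acid and peracid, it stabilizes positive charge at C1 (needed twice below), and its activating ester is the same 3-methylbutanoate that the target carries on C5, so one acylation of triol 17 installs both. The forward steps must spare the C5 ester, the lactone and the exocyclic methylene.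

**17 ⇒ 16 ⇒ 15 (cut C1–O and C5–O).** The trans C1/C5 diol of 17 is the anti hydrolysis product of β-epoxide 16, itself from alkene 15. This is preferred to the neighbouring cut C1–C2 on a ketone, where the nucleophile would enter anti to the C5 oxygen and give the C1 epimer. The precursor 15 has two stereocentres fewer. The forward reactions need β-face epoxidation (both allylic substituents, C6–O and C10–CH3, are α) and Markovnikov attack of water at the tertiary, propargylic C1 with inversion.

**15 ⇒ 12 + 13 (key; cut C6–O of the lactone and C1–C2).** Enyne lactone 15 is the product of an alkylative allylic transposition: the acetylide of 13 adds to the enone carbonyl of 12, and the resulting tertiary alcohol 14 ionizes to a C1–C5–C6 allyl cation that the C12 carboxyl captures at C6. Against the usual lactone cut at C12–O (esterification of a separately made C6 alcohol), this cut needs no C6 stereocentre in the precursor, makes the C1 configuration of the addition irrelevant, and places the alkene exactly where the diol is needed. 12 has only three stereocentres and no lactone. The forward step must give cis ring fusion (tether control from C7) and lactonization in preference to elimination.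

**12 ⇒ 11 ⇒ 10 (oxidation level of C12).** The acrylic acid is the oxidized isopropenyl group of 10 (allylic oxidation, then alcohol to acid). Nothing else in 10 is electron-rich enough to compete.

**10 ⇒ 9 (reconnect C6–O–C9).** Enone 10 is the retro-oxa-Michael product of 8-oxabicyclo[3.2.1]octan-3-one 9. The detour through 9 is taken because in the rigid bicycle the C10 methyl equilibrates to the equatorial position, trans to C9–O, whereas the monocyclic ketone offers no such control. The forward step needs enolization at C5 (CH2) and not at C10.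

**9 ⇒ 5 ⇒ 4 ⇒ 3 ⇒ 2 ⇒ 1 (remove C5; chiral pool).** The seven-membered ring is the one-carbon ring expansion (cyclopropanation and ring opening of silyl enol ether 4 via 5) of a cyclohexanone. Hydroxy ketone 3 is carvone with C9–O added through epoxide 2. (R)-Carvone (1) supplies C1 (its carbonyl carbon), C10 with its methyl, C9, C8, C7 with the correct absolute configuration, C6, and C11–C13 as the isopropenyl group; only C5 is inserted.

## Roads not taken

**Alternative 1:** (the obvious one) Cut C6–C7 and the lactone C–O: an intramolecular Barbier or Nozaki–Hiyama–Kishi allylation (CrCl2 or indium) of the ω-formyl 2-(bromomethyl)enoate A1 would close the seven-membered ring and the lactone together. A1 must already carry C1 (quaternary), C5, C9 and C10, all made by acyclic aldol-type chemistry with three differently protected oxygens, so the run-up is longer than the whole chosen route. The ring closure onto an α-alkoxy aldehyde next to a quaternary carbinol also gives no dependable C5/C6 relationship (Felkin and chelate models oppose each other). The chosen plan takes the ring and C7 from carvone and sets C6 by a tether.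

**Alternative 2:** Cut two ring bonds (C5–C6 and C9–C10) in a (4+3) cycloaddition of furan A2 with a 1-benzyloxy-3-methyl-2-oxyallyl cation to give oxabicycle A3, which carries all seven ring carbons, the C1 carbonyl, a C5 oxygen and a C6–O–C9 bridge. A3 is racemic unless a chiral auxiliary is added. Its C7=C8 alkene is nearly symmetric, so the C11 unit cannot be placed on C7 regioselectively. The bridging oxygen sits on the wrong face of C6 for the cis-lactone, and the equatorial C5 oxygen is epimeric to the one needed. The chosen plan reaches the same bicyclic type (9) enantiopure, with C7 already substituted.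

**Alternative 3:** Keep the carvone ring expansion but cut C1–C2 last: nucleophilic epoxidation of enone 12 on the β face and acid lactonization would give hydroxy keto lactone A4 with C5 and C6 correctly set, and an acyl-anion equivalent would then be added to the C1 ketone. Polar Felkin–Anh and chelate models both put the nucleophile anti to the C5 oxygen of A4, which places the new carbon on the α face and the hydroxyl on the β face, the wrong configuration at C1. The strongly basic nucleophile would also meet a lactone next to an enolizable α-hydroxy ketone. The chosen plan adds the carbon before any C1 stereochemistry matters and sets C1 by an anti epoxide opening.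

Key step: step 9

## Route

Step 1
Reactants: 1 (R)-(−)-carvone
Product: 2 (1R,4R,6R)-1-methyl-4-(prop-1-en-2-yl)-7-oxabicyclo[4.1.0]heptan-2-one
Conditions: 30% H2O2, NaOH (cat.), MeOH, 0 °C
Reagents that add atoms: hydrogen peroxide, OO
Why: Weitz–Scheffer nucleophilic epoxidation of the enone; hydroperoxide attacks the β-carbon (future C9) anti to the isopropenyl group, which fixes C9–O on the β face, and the isopropenyl alkene does not react.

Step 2
Reactants: 2 carvone epoxide
Product: 3 (2R,3R,5R)-3-hydroxy-2-methyl-5-(prop-1-en-2-yl)cyclohexan-1-one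
Conditions: SmI2, THF/MeOH, −90 °C
Reagents that add atoms: none
Why: Reductive cleavage of the Cα–O bond of an α,β-epoxy ketone by divalent samarium (ketyl, β-elimination to the enolate, protonation); the C9–O bond is untouched, and the C10 epimer ratio does not matter because C10 is equilibrated in step 5 (3 is drawn as the expected 2,3-cis isomer).

Step 3
Reactants: 3 hydroxy ketone
Product: 4 (3R,5R,6R)-6-methyl-3-(prop-1-en-2-yl)-1,5-bis(trimethylsilyloxy)cyclohex-1-ene
Conditions: Me3SiCl, Et3N, THF, 0 °C; then LiN(i-Pr)2, Me3SiCl, −78 °C
Reagents that add atoms: chlorotrimethylsilane, C[Si](C)(C)Cl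
Why: Silylation of the alcohol, then kinetic deprotonation on the CH2 side (future C6) with the chlorosilane present, so the enolate is trapped before it can equilibrate toward C10 and expel the β-silyloxy group.

Step 4
Reactants: 4 bis-silyl compound
Product: 5 2-methyl-5-(prop-1-en-2-yl)-1,3-bis(trimethylsilyloxy)bicyclo[4.1.0]heptane (new CH2 trans to the isopropenyl group; other centres as in 4)
Conditions: Et2Zn, CH2I2, CH2Cl2, 0 °C
Reagents that add atoms: diiodomethane, ICI
Why: Simmons–Smith cyclopropanation; the electrophilic zinc carbenoid should react fastest with the silyl enol ether, the more electron-rich of the two alkenes, on the face opposite the neighbouring isopropenyl group; the new CH2 is the future C5.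

Step 5
Reactants: 5 siloxycyclopropane
Product: 9 (1R,2S,5R,6S)-2-methyl-6-(prop-1-en-2-yl)-8-oxabicyclo[3.2.1]octan-3-one, via chloro ketone 6 (not isolated), via hydroxy enone 7 (not isolated), via axial-methyl oxabicycle 8 (not isolated)
Conditions: FeCl3, DMF, 0 °C → rt; NaOAc, MeOH, reflux; K2CO3, MeOH, rt
Reagents that add atoms: none
Why: Ito–Saegusa ring expansion: one-electron oxidation by FeCl3 opens the internal cyclopropane bond to the ring-enlarged β-chloro ketone 6, and NaOAc/MeOH eliminates HCl and removes the silyl ether to give 7. The β-oriented C9–OH of 7 then adds across the ring to C6 of the enone (5-exo oxa-Michael), and in the rigid bicycle K2CO3 epimerizes the C10 methyl from axial (8) to equatorial (9), which is α and trans to C9–O.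

Step 6
Reactants: 9 oxabicyclic ketone
Product: 10 (4R,6R,7S)-6-[(tert-butyldimethylsilyl)oxy]-7-methyl-4-(prop-1-en-2-yl)cyclohept-2-en-1-one
Conditions: LiN(i-Pr)2, THF, −78 → −20 °C; t-BuMe2SiOTf, −78 → 0 °C
Reagents that add atoms: tert-butyldimethylsilyl trifluoromethanesulfonate, CC(C)(C)[Si](C)(C)OS(=O)(=O)C(F)(F)F
Why: Kinetic enolization at the CH2 (C5) and not at the methyl-bearing C10, E1cB (retro-oxa-Michael) cleavage of the C6–O bond, and silylation of the released C9 alkoxide; C9 and C10 are untouched and the C5=C6 enone returns.

Step 7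
Reactants: 10 enone
Product: 11 (4R,6R,7S)-6-[(tert-butyldimethylsilyl)oxy]-4-(3-hydroxyprop-1-en-2-yl)-7-methylcyclohept-2-en-1-one
Conditions: SeO2 (cat.), t-BuOOH, CH2Cl2, rt
Reagents that add atoms: tert-butyl hydroperoxide, CC(C)(C)OO
Why: Riley-type allylic oxidation (ene reaction, then [2,3]-shift) at the methyl group of the only electron-rich alkene; the enone alkene is inert and methyl is preferred to the methine C7 in 1,1-disubstituted alkenes.

Step 8
Reactants: 11 allylic alcohol
Product: 12 2-[(1R,5S,6R)-6-[(tert-butyldimethylsilyl)oxy]-5-methyl-4-oxocyclohept-2-en-1-yl]prop-2-enoic acid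
Conditions: TEMPO (cat.), NaOCl (cat.), NaClO2, MeCN/phosphate buffer pH 6.7, 35 °C
Reagents that add atoms: sodium chlorite, [Na+].[O-]Cl=O
Why: Oxoammonium oxidation of the primary allylic alcohol to the enal and chlorite (Pinnick-type) oxidation to the acid in one pot near neutrality, which spares the silyl ether, the enone and the epimerizable C10; any enal formed in step 7 converges here.

Step 9
Reactants: 12 enone acid; 13 (S)-but-3-yn-2-ol
Product: 15 enyne lactone (cis-fused α-methylene-γ-butyrolactone with C6–O and C7–C11 α; C1=C5 double bond; C1 bears (3S)-3-hydroxybut-1-ynyl; 9β-OSi(t-Bu)Me2; 10α-CH3), via tertiary alcohol 14 (not isolated)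
Conditions: 13 (3 equiv), n-BuLi (6 equiv), CeCl3, THF, −78 °C; 12; AcOH quench; then camphorsulfonic acid (cat.), CH2Cl2, 0 °C → rt
Reagents that add atoms: none
Why: The cerium acetylide of 13 adds 1,2 to the enone carbonyl of 12 (the carboxylate is inert) to give 14 as a mixture of C1 epimers, which does not matter. Camphorsulfonic acid then ionizes the tertiary alcohol, which is both allylic and propargylic, to an allyl cation spread over C1–C5–C6. The C12 carboxyl, held on C7 next to C6, captures the C6 terminus in a 5-exo closure of the γ-lactone ring (O–C12–C11–C7–C6), and the double bond settles at C1=C5 in conjugation with the alkyne. The closest known reaction type is the acid-catalysed dehydrative allylic substitution (SN1′ lactonization) of allylic alcohols by tethered carboxylic acids, the ring-forming half of an alkylative 1,3-transposition. The only new stereocentre, C6, is set by C7: the short tether delivers oxygen to the α face of the planar C6, so C6–O forms cis to C7–C11. The step needs lactonization to beat E1 loss of the C10 proton, Meyer–Schuster hydration and capture by the C9 silyl ether oxygen; a 5-exo intramolecular carboxyl in an anhydrous, weakly acidic medium should secure the first two, and the low nucleophilicity of the hindered silyl ether the third. Attack of the carboxyl at C1 would need a bridged seven-membered lactone and is not expected.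

Step 10
Reactants: 15 enyne lactone
Product: 16 1β,5β-epoxide of 15 (epoxide oxygen β; alkynyl group on C1 α)
Conditions: m-CPBA, NaHCO3, CH2Cl2, 0 °C
Reagents that add atoms: 3-chloroperbenzoic acid, OOC(=O)c1cccc(Cl)c1
Why: Prilezhaev epoxidation of the only electron-rich alkene (the acrylate and the alkyne do not react); both allylic substituents, C6–O and the C10 methyl, lie on the α face, so the peracid should attack the β face.

Step 11
Reactants: 16 epoxide
Product: 17 triol (1α-OH with the alkynyl group now β; 5β-OH; side-chain 3-OH)
Conditions: HClO4 (cat.), THF/H2O, 0 °C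
Reagents that add atoms: water, O
Why: Acid-catalysed epoxide hydrolysis: water attacks the tertiary, propargylic C1 from the α face with inversion while the epoxide oxygen stays on C5 (β), giving the trans-diol; C5, flanked by the lactone oxygen, is deactivated toward attack.

Step 12
Reactants: 17 triol
Product: 18 bis(3-methylbutanoate) (esters on C5–O and on the side-chain C4–O; C1–OH free)
Conditions: (i-BuCO)2O (3 equiv), DMAP (cat.), Et3N, CH2Cl2, 0 °C → rt
Reagents that add atoms: 3-methylbutanoic anhydride, CC(C)CC(=O)OC(=O)CC(C)C
Why: DMAP-catalysed acyl transfer to the two secondary alcohols; the tertiary C1–OH does not react. The C5 ester is the one in the target and the propargylic ester is the handle for step 14.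

Step 13
Reactants: 18 diester
Product: 19 C1 triethylsilyl ether of 18
Conditions: Et3SiOTf, 2,6-lutidine, CH2Cl2, −78 → 0 °C
Reagents that add atoms: triethylsilyl trifluoromethanesulfonate, CC[Si](CC)(CC)OS(=O)(=O)C(F)(F)F
Why: Silyl triflates silylate hindered tertiary alcohols; the ether blocks 5-endo attack of C1–OH on the gold-activated allene of step 14, which would give a dihydrofuranone.

Step 14
Reactants: 19 propargylic ester
Product: 20 bis-silyl ether of the target (C1–OSiEt3, C9–OSi(t-Bu)Me2, (E)-but-2-enoyl on C1)
Conditions: Ph3PAuNTf2 (2 mol %), butan-2-one/H2O, rt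
Reagents that add atoms: none
Why: Cationic monovalent gold triggers the [3,3]-sigmatropic 1,3-acyloxy shift of the internal propargylic ester to the allenyl ester, whose hydrolysis leaves the former ester carbonyl oxygen on C2 and gives the thermodynamically preferred (E)-enone; C4 becomes sp2 and the non-propargylic C5 ester is unaffected.

Step 15
Reactants: 20 bis-silyl ether
Product: 21 (3aS,5R,6S,7S,8S,8aR)-7-[(2E)-but-2-enoyl]-5,7-dihydroxy-6-methyl-3-methylidene-2-oxooctahydro-2H-cyclohepta[b]furan-8-yl 3-methylbutanoate
Conditions: HF·pyridine, THF, 0 °C → rt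
Reagents that add atoms: none
Why: Fluoride cleavage of both silyl ethers under acidic, non-basic conditions that spare the α-methylene lactone, the enone and the ester.

## Compound list

1 | (R)-(−)-carvone | CC1=CC[C@H](CC1=O)C(C)=C | starting material
2 | (1R,4R,6R)-1-methyl-4-(prop-1-en-2-yl)-7-oxabicyclo[4.1.0]heptan-2-one | C[C@@]12O[C@@H]1C[C@@H](C(C)=C)CC2=O | intermediate
3 | (2R,3R,5R)-3-hydroxy-2-methyl-5-(prop-1-en-2-yl)cyclohexan-1-one | C[C@@H]1[C@H](O)C[C@@H](C(C)=C)CC1=O | intermediate
4 | (3R,5R,6R)-6-methyl-3-(prop-1-en-2-yl)-1,5-bis(trimethylsilyloxy)cyclohex-1-ene | C[C@@H]1[C@H](O[Si](C)(C)C)C[C@@H](C(C)=C)C=C1O[Si](C)(C)C | intermediate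
5 | 2-methyl-5-(prop-1-en-2-yl)-1,3-bis(trimethylsilyloxy)bicyclo[4.1.0]heptane, CH2 trans to isopropenyl | C[C@@H]1[C@H](O[Si](C)(C)C)C[C@@H](C(C)=C)[C@@H]2C[C@]12O[Si](C)(C)C | intermediate
6 | 3-chloro-7-methyl-4-(prop-1-en-2-yl)-6-(trimethylsilyloxy)cycloheptan-1-one (C3 epimers) | C[C@@H]1[C@H](O[Si](C)(C)C)C[C@@H](C(C)=C)C(Cl)CC1=O | intermediate (not isolated)
7 | (4R,6R,7R)-6-hydroxy-7-methyl-4-(prop-1-en-2-yl)cyclohept-2-en-1-one | C[C@@H]1[C@H](O)C[C@@H](C(C)=C)C=CC1=O | intermediate (not isolated)
8 | (1R,2R,5R,6S)-2-methyl-6-(prop-1-en-2-yl)-8-oxabicyclo[3.2.1]octan-3-one (methyl axial) | C[C@H]1C(=O)C[C@H]2O[C@@H]1C[C@H]2C(C)=C | intermediate (not isolated)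
9 | (1R,2S,5R,6S)-2-methyl-6-(prop-1-en-2-yl)-8-oxabicyclo[3.2.1]octan-3-one (methyl equatorial, isopropenyl endo) | C[C@@H]1C(=O)C[C@H]2O[C@@H]1C[C@H]2C(C)=C | intermediate
10 | (4R,6R,7S)-6-[(tert-butyldimethylsilyl)oxy]-7-methyl-4-(prop-1-en-2-yl)cyclohept-2-en-1-one | C[C@H]1[C@H](O[Si](C)(C)C(C)(C)C)C[C@@H](C(C)=C)C=CC1=O | intermediate
11 | (4R,6R,7S)-6-[(tert-butyldimethylsilyl)oxy]-4-(3-hydroxyprop-1-en-2-yl)-7-methylcyclohept-2-en-1-one | C[C@H]1[C@H](O[Si](C)(C)C(C)(C)C)C[C@@H](C(=C)CO)C=CC1=O | intermediate
12 | 2-[(1R,5S,6R)-6-[(tert-butyldimethylsilyl)oxy]-5-methyl-4-oxocyclohept-2-en-1-yl]prop-2-enoic acid | C[C@H]1[C@H](O[Si](C)(C)C(C)(C)C)C[C@@H](C(=C)C(=O)O)C=CC1=O | intermediate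
13 | (S)-but-3-yn-2-ol | C[C@H](O)C#C | starting material
14 | 2-[(1R,5S,6R)-6-[(tert-butyldimethylsilyl)oxy]-4-hydroxy-4-[(3S)-3-hydroxybut-1-yn-1-yl]-5-methylcyclohept-2-en-1-yl]prop-2-enoic acid (both C4 epimers of the ring, i.e. C1 of the skeleton) | C[C@H]1[C@H](O[Si](C)(C)C(C)(C)C)C[C@@H](C(=C)C(=O)O)C=CC1(O)C#C[C@H](C)O | intermediate (not isolated)
15 | enyne lactone: cis-fused α-methylene-γ-butyrolactone (6α-O, 7α-C11), C1=C5 alkene, C1 bearing (3S)-3-hydroxybut-1-ynyl, 9β-silyloxy, 10α-methyl | C=C1C(=O)O[C@@H]2[C@H]1C[C@@H](O[Si](C)(C)C(C)(C)C)[C@H](C)C(C#C[C@H](C)O)=C2 | intermediate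
16 | 1β,5β-epoxide of 15 (alkynyl on C1 α) | C=C1C(=O)O[C@@H]2[C@H]1C[C@@H](O[Si](C)(C)C(C)(C)C)[C@H](C)[C@@]3(C#C[C@H](C)O)O[C@@H]23 | intermediate
17 | triol: 1α-OH (alkynyl β), 5β-OH, side-chain (3S)-OH; lactone, 9β-silyloxy and 10α-methyl as in 15 | C=C1C(=O)O[C@@H]2[C@H]1C[C@@H](O[Si](C)(C)C(C)(C)C)[C@H](C)[C@@](O)(C#C[C@H](C)O)[C@H]2O | intermediate
18 | bis(3-methylbutanoate) of 17 (C5–O and side-chain C4–O) | C=C1C(=O)O[C@@H]2[C@H]1C[C@@H](O[Si](C)(C)C(C)(C)C)[C@H](C)[C@@](O)(C#C[C@H](C)OC(=O)CC(C)C)[C@H]2OC(=O)CC(C)C | intermediate
19 | C1 triethylsilyl ether of 18 | C=C1C(=O)O[C@@H]2[C@H]1C[C@@H](O[Si](C)(C)C(C)(C)C)[C@H](C)[C@@](O[Si](CC)(CC)CC)(C#C[C@H](C)OC(=O)CC(C)C)[C@H]2OC(=O)CC(C)C | intermediate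
20 | 1-O-triethylsilyl-9-O-(tert-butyldimethylsilyl) derivative of the target | C=C1C(=O)O[C@@H]2[C@H]1C[C@@H](O[Si](C)(C)C(C)(C)C)[C@H](C)[C@@](O[Si](CC)(CC)CC)(C(=O)/C=C/C)[C@H]2OC(=O)CC(C)C | intermediate
21 | (3aS,5R,6S,7S,8S,8aR)-7-[(2E)-but-2-enoyl]-5,7-dihydroxy-6-methyl-3-methylidene-2-oxooctahydro-2H-cyclohepta[b]furan-8-yl 3-methylbutanoate | C=C1C(=O)O[C@@H]2[C@H]1C[C@@H](O)[C@H](C)[C@@](O)(C(=O)/C=C/C)[C@H]2OC(=O)CC(C)C | target

## Step count and least certain steps

Total step count: 15. Longest linear sequence: 15 steps, from 1 to 21; 13 is used as purchased.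

**Step 9 (key step).** The cation may escape lactonization: E1 loss of the C10 proton, Meyer–Schuster-type hydration of the propargylic cation, or capture by the C9 silyl ether oxygen (which would rebuild the oxabicycle) all compete with the 5-exo carboxyl capture, and closure on the β face would give the trans-fused lactone. Fallback: setting out from 14, oxidative 1,3-transposition with pyridinium chlorochromate (C5H5NH[CrO3Cl], Dauben–Babler oxidation) converts both C1 epimers into the same enynone keto acid F1 (C6 ketone, C1=C5 alkene; the side-chain carbinol is oxidized as well). 1,2-Reduction with NaBH4/CeCl3 delivers hydride anti to the C7 side chain and reduces the side-chain ketone; the resulting 6α-hydroxy acid lactonizes on acidification. This rejoins the route at 15, accompanied by its C4 epimer, which is harmless because C4 becomes sp2 in step 14.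

**Step 4.** The zinc carbenoid may also cyclopropanate the isopropenyl group, or zinc iodide may cleave the silyl enol ether before it reacts. Fallback: setting out from 3, Me3SiCl/imidazole gives the silyl ether F2; Me3SiCHN2/BF3·OEt2 inserts one carbon on the CH2 side (the less substituted carbon migrates) to give the cycloheptanone F3; kinetic silyl enol ether formation and Pd(OAc)2 (Saegusa–Ito dehydrogenation) give the enone F4; K2CO3/MeOH then removes the silyl group and closes the bicycle, rejoining the route at 9.

**Step 6.** Deprotonation at C10 would cleave C9–O instead of C6–O, and silylation of the enolate oxygen may outrun ring opening. Fallback: setting out from 9, LiN(i-Pr)2/Me3SiCl at −78 °C gives the kinetic silyl enol ether F5, which is isolated so that its regiochemistry is secured. t-BuMe2SiOTf in CH2Cl2 then silylates the bridging oxygen, and the enol ether expels it (cationic, silyl-transfer ring opening in place of the anionic E1cB), rejoining the route at 10.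

**Step 11.** A free propargylic cation at C1 would erode the inversion (loss of facial fidelity), and a hydride shift from C5 or SN2′ attack at the alkyne could divert the epoxide. Fallback: setting out from 15, N-bromosuccinimide in aqueous THF forms the bromonium ion on the β face and water enters at the tertiary C1 from the α face to give the bromohydrin F6 (1α-OH, 5β-Br). K2CO3 in acetone closes the α-epoxide F7 with inversion at C5. Cesium 3-methylbutanoate in DMF opens F7 by SN2 at C5, its only non-quaternary carbon, from the β face to give the mono-ester F8. 3-Methylbutanoic anhydride/DMAP then acylates the propargylic alcohol and rejoins the route at 18.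

## Further compounds

F1 | step 9 | 2-[(1S,5R,6R)-6-[(tert-butyldimethylsilyl)oxy]-5-methyl-7-oxo-4-(3-oxobut-1-yn-1-yl)cyclohept-3-en-1-yl]prop-2-enoic acid (enynone keto acid; skeleton C6 ketone, C1=C5 alkene) | OC(=O)C(=C)[C@@H]1C[C@@H](O[Si](C)(C)C(C)(C)C)[C@H](C)C(C#CC(C)=O)=CC1=O
F2 | step 4 | (2R,3R,5R)-2-methyl-5-(prop-1-en-2-yl)-3-(trimethylsilyloxy)cyclohexan-1-one | C[C@@H]1[C@H](O[Si](C)(C)C)C[C@@H](C(C)=C)CC1=O
F3 | step 4 | 7-methyl-4-(prop-1-en-2-yl)-6-(trimethylsilyloxy)cycloheptan-1-one (centres as in 3) | C[C@@H]1[C@H](O[Si](C)(C)C)C[C@@H](C(C)=C)CCC1=O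
F4 | step 4 | 7-methyl-4-(prop-1-en-2-yl)-6-(trimethylsilyloxy)cyclohept-2-en-1-one (trimethylsilyl ether of 7) | C[C@@H]1[C@H](O[Si](C)(C)C)C[C@@H](C(C)=C)C=CC1=O
F5 | step 6 | kinetic trimethylsilyl enol ether of 9 (4-methyl-6-(prop-1-en-2-yl)-3-(trimethylsilyloxy)-8-oxabicyclo[3.2.1]oct-2-ene) | C[C@@H]1C(O[Si](C)(C)C)=C[C@H]2O[C@@H]1C[C@H]2C(C)=C
F6 | step 11 | bromohydrin of 15 (1α-OH, alkynyl β, 5β-Br) | C=C1C(=O)O[C@@H]2[C@H]1C[C@@H](O[Si](C)(C)C(C)(C)C)[C@H](C)[C@@](O)(C#C[C@H](C)O)[C@H]2Br
F7 | step 11 | 1α,5α-epoxide (alkynyl on C1 β) | C=C1C(=O)O[C@@H]2[C@H]1C[C@@H](O[Si](C)(C)C(C)(C)C)[C@H](C)[C@]3(C#C[C@H](C)O)O[C@H]23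
F8 | step 11 | 5-O-(3-methylbutanoyl) derivative of 17 (side-chain alcohol free) | C=C1C(=O)O[C@@H]2[C@H]1C[C@@H](O[Si](C)(C)C(C)(C)C)[C@H](C)[C@@](O)(C#C[C@H](C)O)[C@H]2OC(=O)CC(C)C
A1 | alternative 1 | methyl (Z)-2-(bromomethyl)alk-2-enoate bearing the C6 aldehyde, with C9–OSi(t-Bu)Me2, C10–CH3, C1(OSiEt3)(silyloxybutynyl) and C5–O-(4-methoxybenzyl) | BrC/C(C(=O)OC)=C\C[C@@H](O[Si](C)(C)C(C)(C)C)[C@H](C)[C@@](O[Si](CC)(CC)CC)(C#C[C@H](C)O[Si](C)(C)C(C)(C)C)[C@H](C=O)OCc1ccc(OC)cc1
A2 | alternative 2 | furan | c1ccoc1
A3 | alternative 2 | 2-(benzyloxy)-4-methyl-8-oxabicyclo[3.2.1]oct-6-en-3-one (both substituents equatorial) | C[C@@H]1C(=O)[C@H](OCc2ccccc2)[C@H]3O[C@@H]1C=C3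
A4 | alternative 3 | 5β-hydroxy C1-keto lactone (6α,7α-cis-fused α-methylene lactone, 9β-silyloxy, 10α-methyl) | C=C1C(=O)O[C@@H]2[C@H]1C[C@@H](O[Si](C)(C)C(C)(C)C)[C@H](C)C(=O)[C@H]2O
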